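## The problem

Target **26** is a bicyclo[3.3.1]nonane-2,4,9-trione. Ring A (C1, C2, C3, C4, C5, C9) is an enolised cyclohexane-1,3-dione, and it shares C1, C9 and C5 with the cyclohexanone ring B (C1, C8, C7, C6, C5, C9). C1 is the bridgehead carrying the (R)-2-methylbutanoyl group, C3 carries the 3-hydroxy-3-methylbutyl chain, C5 is the prenylated bridgehead, C7 the prenylated methine, C8 the gem-dimethyl carbon and C9 the bridging ketone. The hardest bond is C1–C8, which joins two fully substituted carbons, one of them flanked by three carbonyl groups. There are four stereocentres. C1 and C5 are tied together by the one-carbon bridge, so a single event sets both; C7 sits equatorial on the chair of ring B and can be set thermodynamically while it still carries an enolisable group. The fourth, the α-carbon of the acyl side chain, is too remote for the core to control and lies α to a ketone, so it is bought as (R)-2-methylbutanoic acid **1** and kept away from strong base. The two prenyl groups and the tertiary alcohol all cyclise onto the ring A enol oxygen under acid, and the triacylated C1 is open to retro-Claisen cleavage by hard nucleophiles, so late steps must be neutral or mildly basic and the tertiary alcohol must come last. The enabling feature is that C1, C3 and C5 alternate with the oxygenated carbons C2, C4 and C9: ring A is a dearomatised acylphloroglucinol whose C5 and C1 are spanned by the three-carbon unit C6–C7–C8, which invites annulation of a C6/C8 bis-electrophile, activated at C7, onto a phloroglucinol.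

## Retrosynthesis

**Side chain at C3.** Cutting one methyl–carbinol bond of **26** gives methyl ketone **25**, and cutting the C3–CH2 bond of **25** gives the C3-unsubstituted dione **23** and methyl vinyl ketone **24**. The neighbouring cuts are worse: a C3 prenyl group could not be hydrated beside two other prenyl groups, and a saturated alkyl halide would alkylate the dione on oxygen. The forward steps ask for a C-selective Michael addition of a cyclic 1,3-dione and for methyl addition to an unhindered ketone in the presence of the hindered C9 and C1-acyl ketones.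

**The surplus acyl group.** **23** is traced back to chloride **22** and then to triketone **20**, which carries a second (R)-2-methylbutanoyl group on C3. This group is what makes the arene precursor symmetrical, so it must be removable. Direct retro-Claisen cleavage is not trusted: under base the triketone is a delocalised anion and the least electrophilic site of the molecule, and under acid the prenyl groups cyclise. Chlorination at C3 instead makes that carbon tetrahedral and non-enolisable, so methoxide can cleave the exocyclic acyl group under mild conditions; zinc then removes the chlorine.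

**Prenyl at C7.** The C7 prenyl group of **20** is cut at its double bond to give aldehyde **19**, and **19** is cut by one carbon to the C7 carbaldehyde **17**. The formyl group is the activating group the annulation needs, and it lets C7 equilibrate to the equatorial position before it is fixed. The acidic triketone stays in place during both Wittig steps and protects C3 from aldol reaction with the aldehyde.

**Key cut.** Breaking C5–C6 and C1–C8 of **17** gives the symmetrical arene **6** and the enal **14**, in which the methylene carbon becomes C6 and the acetate-bearing carbon becomes C8. With a mono-acyl dialkyl phloroglucinol the second bond would be free to form at the alkyl-bearing carbon and give the isomeric core. With two identical acyl groups either closure puts an acyl group on the bridgehead. The precursor is far simpler: an achiral-core arene with two chiral-pool side chains and a C8 enal. The forward reaction must alkylate C5, lose acetate, close a congested C–C bond, and tell the two acyl-bearing carbons apart.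

**Arene.** **6** is cut at the arene–prenyl bond to **4** and prenyl bromide **5**; **4** is cut at both aryl–acyl bonds to phloroglucinol **3** and acid chloride **2**, made from **1**. Only one ring carbon of **4** is free, so C-prenylation has a single site.

**Enal.** The aldehyde of **14** comes from alcohol **13**, freed from silyl ether **12**. **12** is cut at the vinyl–carbinol bond to the vinyllithium from bromide **8** and acetone **9**, and **8** comes from 2-bromoprop-2-en-1-ol **7**. The tertiary alkoxide is acetylated in the flask, before the enal exists, because nucleophilic acylation catalysts would transpose the tertiary allylic acetate of an enal.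

## Roads not taken

**Alternative 1: decarboxylative radical closure.** The cut is C7–C8. The precursor is redox-active ester **A1**, a ring A dione with an isopropylidene group on C1 and an N-acyloxyphthalimide on C7. Under visible light with Ru(bpy)3(PF6)2 and Hantzsch ester it would lose CO2; the C7 radical would add to C8 and hydrogen transfer to the bridgehead radical would give **A2**. Its merit is real: the ring-closing bond forms irreversibly, with matched polarity, under neutral conditions, and radical additions tolerate a quaternary terminus. On the bond-forming event alone this road is probably more reliable than a reversible Michael closure between two fully substituted carbons. Its weak points for this target are that **A2** has hydrogen at C1, so the α-branched acyl group must later be forced onto a bridgehead next to the gem-dimethyl carbon; that the C3 chloride and the methyl ether must be exchanged; that 5-exo attack at C1 competes geometrically; that C7 is set kinetically with no chance of correction; and that the C5 configuration of **A1** needs its own asymmetric step. Against the better closing step, the chosen plan sets the acyl group being in place from the first step and two fragments giving both bonds and three stereocentres at once.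

**Alternative 2: asymmetric Diels–Alder assembly of ring B.** The cuts are C6–C7 and C1–C8, made before ring A exists. Diene **A3** and dienophile **A4** would combine under Cu(SbF6)2 with a chiral tert-butyl bis(oxazoline) ligand to give **A5**. The regiochemistry is matched, and the absolute configuration at C7 would rest on a well-understood chelate model; in predictability of absolute control this road is better than an ion pair that must tell two near-equivalent carbons apart. Its weak points are the poor reactivity of a β,β-dimethyl dienophile, the fact that only C7 is set, and the later annulation of ring A across C1 and C5 with uncertain facial selectivity relative to C7. That annulation again leaves hydrogen at C1, and the imide needs three further steps to become prenyl. The chosen plan answers with a much shorter sequence and with quaternary centres that are formed already carrying their final substituents.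

**Alternative 3: oxidative ring expansion of a fused hydrindanone.** The cut is again C1–C8, but the bond would arise by a 1,2-shift. In the cis-fused hydroxy ketone **A6**, PhI(OAc)2 with KOH in methanol would functionalise C1, and the C9 alkoxide would push C8 from C9 to C1, giving **A7**. An intramolecular shift is insensitive to congestion and irreversible, and C5 and C7 are set in a simpler fused ring; for the C1–C8 bond itself this is as attractive as the chosen closure. The weak points are that these conditions usually give α-hydroxy dimethyl acetals, that C5 could migrate in place of C8, and that **A7** lacks both the C1 acyl group and the C3 chain. Bridgehead acylation therefore returns, and the absolute configuration must be built into **A6** separately. The chosen plan is more convergent and avoids bridgehead acylation altogether; it pays with two steps to remove the surplus acyl group.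

Key step: step 8

Assumption: either O-allyl-N-(9-anthracenylmethyl)cinchoninium or -cinchonidinium bromide is taken to favour the (1R,5S) core of **17**; the sense of induction cannot be derived from structure alone, and one calibration run settles the choice of salt.

Remark: the ring A vinylogous acids **17**–**26** are written as C4 enols and equilibrate with the C2 enols; core numbering is as defined in the first section.

## Route

Step 1
Reactants: 1 (2R)-2-methylbutanoic acid
Product: 2 (2R)-2-methylbutanoyl chloride
Conditions: (COCl)2, DMF (cat.), CH2Cl2, 0 °C to rt; distillation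
Reagents that add atoms: oxalyl chloride, O=C(Cl)C(Cl)=O
Why: Acid chloride formation through the Vilsmeier-type chloroiminium catalyst; no amine base is present, so ketene formation and loss of the α-stereocentre are not expected.

Step 2
Reactants: 3 phloroglucinol; 2 (2R)-2-methylbutanoyl chloride
Product: 4 1,1'-(2,4,6-trihydroxy-1,3-phenylene)bis[(2R)-2-methylbutan-1-one]
Conditions: 2 (2.2 equiv), AlCl3, PhNO2–CH2Cl2, 0 °C to rt; aq. HCl
Reagents that add atoms: none
Why: Double Friedel–Crafts C-acylation of the electron-rich arene, stopping at the diketone because each acyl group deactivates the ring further. The aluminium-chelated aryl ketones resist enolisation, so the (R)-centres should be kept; their integrity is to be checked at this stage.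

Step 3
Reactants: 4 1,1'-(2,4,6-trihydroxy-1,3-phenylene)bis[(2R)-2-methylbutan-1-one]; 5 1-bromo-3-methylbut-2-ene
Product: 6 1,1'-[2,4,6-trihydroxy-5-(3-methylbut-2-en-1-yl)-1,3-phenylene]bis[(2R)-2-methylbutan-1-one]
Conditions: 5 (1.05 equiv), aq. KOH (10 %), 0 °C
Reagents that add atoms: none
Why: C-alkylation of the phenoxide in water (SN2 on the allylic bromide) at the only free ring carbon; hydrogen bonding to water suppresses O-alkylation and one equivalent of 5 limits geminal diprenylation.

Step 4
Reactants: 7 2-bromoprop-2-en-1-ol
Product: 8 [(2-bromoprop-2-en-1-yl)oxy](tert-butyl)dimethylsilane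
Conditions: TBSCl, imidazole, CH2Cl2, 0 °C to rt
Reagents that add atoms: tert-butyl(chloro)dimethylsilane, CC(C)(C)[Si](C)(C)Cl
Why: Standard silylation of a primary alcohol, needed so that the vinyl bromide can be lithiated.

Step 5
Reactants: 8 [(2-bromoprop-2-en-1-yl)oxy](tert-butyl)dimethylsilane; 9 acetone
Product: 12 3-{[tert-butyl(dimethyl)silyl]oxymethyl}-2-methylbut-3-en-2-yl acetate, via vinyllithium 10 (not isolated), via lithium alkoxide 11 (not isolated)
Conditions: t-BuLi (2.1 equiv), Et2O, −78 °C; 9; Ac2O, −78 to 0 °C
Reagents that add atoms: acetic anhydride, CC(=O)OC(C)=O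
Why: Bromine–lithium exchange gives the vinyllithium, which adds to acetone; the tertiary lithium alkoxide is acetylated in the flask, so no acylation catalyst ever meets the later enal.

Step 6
Reactants: 12 3-{[tert-butyl(dimethyl)silyl]oxymethyl}-2-methylbut-3-en-2-yl acetate
Product: 13 3-(hydroxymethyl)-2-methylbut-3-en-2-yl acetate
Conditions: HF·pyridine, pyridine, THF, 0 °C
Reagents that add atoms: none
Why: Fluoride cleavage of the primary silyl ether under buffered, slightly acidic conditions, so that no alkoxide forms that could take over the acetyl group by 1,3-migration.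

Step 7
Reactants: 13 3-(hydroxymethyl)-2-methylbut-3-en-2-yl acetate
Product: 14 3-formyl-2-methylbut-3-en-2-yl acetate
Conditions: MnO2, CH2Cl2, rt
Reagents that add atoms: none
Why: MnO2 oxidises the primary allylic alcohol to the 2-substituted acrolein under neutral conditions and leaves the tertiary acetate untouched.

Step 8
Reactants: 6 1,1'-[2,4,6-trihydroxy-5-(3-methylbut-2-en-1-yl)-1,3-phenylene]bis[(2R)-2-methylbutan-1-one]; 14 3-formyl-2-methylbut-3-en-2-yl acetate
Product: 17 (1R,5S,7R)-4-hydroxy-8,8-dimethyl-1,3-bis[(2R)-2-methylbutanoyl]-5-(3-methylbut-2-en-1-yl)-2,9-dioxobicyclo[3.3.1]non-3-ene-7-carbaldehyde, via acetoxy aldehyde Michael adduct 15 (not isolated), via tethered dimethyl enal 16 (not isolated)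
Conditions: O-allyl-N-(9-anthracenylmethyl)cinchoninium or -cinchonidinium bromide (25 mol %, the pseudoenantiomer giving the (1R,5S) core), CsOH·H2O, 4 Å MS, CH2Cl2, −50 to −20 °C; aq. citric acid
Reagents that add atoms: none
Why: The ammonium phenoxide of 6 adds through C5, the only ring carbon without an acyl group, to the methylene terminus of 14 (Michael addition, dearomatising ring A) to give 15, which loses acetate by E1cB to unveil the tethered β,β-dimethyl enal 16. The acyl-bearing enolate carbon C1 then adds to C8 in a 6-endo-trig Michael closure that forms ring B and the bicyclo[3.3.1]nonane; the closest known reaction type is the alkylative dearomatisation–annulation of acylphloroglucinols with α-(acetoxyalkyl)acroleins under cinchona phase-transfer catalysis. Because both candidate carbons carry the same acyl group, either closure leads to the acyl bridgehead, so no constitutional isomer can form. C1 and C5 become stereogenic together in the closure: the one-carbon bridge forces them cis, and the choice between the two acyl-bearing carbons, made inside the chiral ammonium–enolate ion pair, fixes their absolute sense. The two possible cores are diastereomers because of the (R) side chains, so the minor one can be removed by chromatography. C7 is set by protonation and enolate equilibration of the aldehyde, which places the formyl group equatorial on the chair of ring B, pointing away from ring A. The step needs C- rather than O-closure and must not revert: O-adducts can reopen by retro-oxa-Michael, whereas the C-adduct is trapped once its aldehyde enolate is protonated by the far more acidic triketone, and the low temperature preserves the kinetic choice of the ion pair.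

Step 9
Reactants: 17 (1R,5S,7R)-4-hydroxy-8,8-dimethyl-1,3-bis[(2R)-2-methylbutanoyl]-5-(3-methylbut-2-en-1-yl)-2,9-dioxobicyclo[3.3.1]non-3-ene-7-carbaldehyde
Product: 19 2-[(1R,5S,7S)-4-hydroxy-8,8-dimethyl-1,3-bis[(2R)-2-methylbutanoyl]-5-(3-methylbut-2-en-1-yl)-2,9-dioxobicyclo[3.3.1]non-3-en-7-yl]acetaldehyde, via methyl enol ether 18 (not isolated)
Conditions: Ph3P(CH2OMe)Cl, KN(SiMe3)2 (2.3 equiv ylide), THF, −78 to 0 °C; then 1 M aq. HCl, rt
Reagents that add atoms: (methoxymethyl)triphenylphosphonium chloride, COC[P+](c1ccccc1)(c1ccccc1)c1ccccc1.[Cl-]; water, O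
Why: Wittig methoxymethylenation of the aldehyde: the first equivalent of ylide deprotonates the triketone, which is thereby protected, and the C9 and acyl ketones are too hindered to react. Mild acid hydrolysis of enol ether 18 then gives the homologous aldehyde, after which C7 can no longer epimerise.

Step 10
Reactants: 19 2-[(1R,5S,7S)-4-hydroxy-8,8-dimethyl-1,3-bis[(2R)-2-methylbutanoyl]-5-(3-methylbut-2-en-1-yl)-2,9-dioxobicyclo[3.3.1]non-3-en-7-yl]acetaldehyde
Product: 20 (1R,5S,7R)-4-hydroxy-8,8-dimethyl-1,3-bis[(2R)-2-methylbutanoyl]-5,7-bis(3-methylbut-2-en-1-yl)bicyclo[3.3.1]non-3-ene-2,9-dione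
Conditions: Ph3P(i-Pr)I, KN(SiMe3)2 (2.3 equiv ylide), THF, −78 °C to rt
Reagents that add atoms: isopropyltriphenylphosphonium iodide, CC(C)[P+](c1ccccc1)(c1ccccc1)c1ccccc1.[I-]
Why: Wittig olefination of the unhindered aldehyde with the non-stabilised isopropylidene ylide gives the trisubstituted alkene of the prenyl group; no stereochemical issue arises.

Step 11
Reactants: 20 (1R,5S,7R)-4-hydroxy-8,8-dimethyl-1,3-bis[(2R)-2-methylbutanoyl]-5,7-bis(3-methylbut-2-en-1-yl)bicyclo[3.3.1]non-3-ene-2,9-dione
Product: 22 (1R,5S,7R)-3-chloro-4-hydroxy-8,8-dimethyl-1-[(2R)-2-methylbutanoyl]-5,7-bis(3-methylbut-2-en-1-yl)bicyclo[3.3.1]non-3-ene-2,9-dione, via 3-chloro tetraketone 21 (not isolated)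
Conditions: K2CO3, NCS (1.0 equiv), MeCN, −20 °C; then MeOH, 0 °C
Reagents that add atoms: N-chlorosuccinimide, O=C1CCC(=O)N1Cl
Why: Electrophilic chlorination of the triketone enolate at C3 gives the non-enolisable α-chloro tricarbonyl 21; methoxide then cleaves the exocyclic acyl group, the least hindered of the three carbonyls on C3, in a retro-Claisen reaction that expels the stabilised 2-chloro-1,3-dione enolate (deacylative halogenation of a β-dicarbonyl compound). The C1 acyl group is spared because its loss would need a bridgehead enolate, and the prenyl alkenes are far less reactive towards NCS than the enolate.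

Step 12
Reactants: 22 (1R,5S,7R)-3-chloro-4-hydroxy-8,8-dimethyl-1-[(2R)-2-methylbutanoyl]-5,7-bis(3-methylbut-2-en-1-yl)bicyclo[3.3.1]non-3-ene-2,9-dione
Product: 23 (1S,5S,7R)-4-hydroxy-8,8-dimethyl-1-[(2R)-2-methylbutanoyl]-5,7-bis(3-methylbut-2-en-1-yl)bicyclo[3.3.1]non-3-ene-2,9-dione
Conditions: Zn, AcOH, THF, 0 °C to rt
Reagents that add atoms: none
Why: Reductive dehalogenation of an α-halo-1,3-dione by zinc (two-electron reduction to the zinc enolate, then protonation); alkenes and hindered ketones are inert, and the descriptor at C1 changes only because the priorities change.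

Step 13
Reactants: 23 (1S,5S,7R)-4-hydroxy-8,8-dimethyl-1-[(2R)-2-methylbutanoyl]-5,7-bis(3-methylbut-2-en-1-yl)bicyclo[3.3.1]non-3-ene-2,9-dione; 24 but-3-en-2-one
Product: 25 (1S,5S,7R)-4-hydroxy-8,8-dimethyl-1-[(2R)-2-methylbutanoyl]-5,7-bis(3-methylbut-2-en-1-yl)-3-(3-oxobutyl)bicyclo[3.3.1]non-3-ene-2,9-dione
Conditions: 24 (1.2 equiv), Et3N (cat.), THF, rt
Reagents that add atoms: none
Why: Michael addition of the cyclic 1,3-dione to methyl vinyl ketone under amine catalysis, C-selective as with simple cyclohexane-1,3-diones; near-stoichiometric enone prevents a second addition.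

Step 14
Reactants: 25 (1S,5S,7R)-4-hydroxy-8,8-dimethyl-1-[(2R)-2-methylbutanoyl]-5,7-bis(3-methylbut-2-en-1-yl)-3-(3-oxobutyl)bicyclo[3.3.1]non-3-ene-2,9-dione
Product: 26 (1S,5S,7R)-4-hydroxy-3-(3-hydroxy-3-methylbutyl)-8,8-dimethyl-1-[(2R)-2-methylbutanoyl]-5,7-bis(3-methylbut-2-en-1-yl)bicyclo[3.3.1]non-3-ene-2,9-dione
Conditions: CeCl3, MeMgBr (3.5 equiv), THF, −78 to −40 °C; aq. NH4Cl
Reagents that add atoms: methylmagnesium bromide, C[Mg]Br
Why: The first equivalent deprotonates the enol, which protects ring A as its enolate; the weakly basic organocerium reagent then adds to the unhindered side-chain methyl ketone in preference to the C9 and C1-acyl ketones, both flanked by fully substituted carbons. The buffered work-up avoids acid-induced cyclisation of the new tertiary alcohol onto the enol.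

## Compound list

1 | (2R)-2-methylbutanoic acid | CC[C@@H](C)C(=O)O | starting material
2 | (2R)-2-methylbutanoyl chloride | CC[C@@H](C)C(Cl)=O | intermediate
3 | phloroglucinol (benzene-1,3,5-triol) | Oc1cc(O)cc(O)c1 | starting material
4 | 1,1'-(2,4,6-trihydroxy-1,3-phenylene)bis[(2R)-2-methylbutan-1-one] | CC[C@@H](C)C(=O)c1c(O)cc(O)c(C(=O)[C@H](C)CC)c1O | intermediate
5 | 1-bromo-3-methylbut-2-ene (prenyl bromide) | CC(C)=CCBr | starting material
6 | 1,1'-[2,4,6-trihydroxy-5-(3-methylbut-2-en-1-yl)-1,3-phenylene]bis[(2R)-2-methylbutan-1-one] | CC[C@@H](C)C(=O)c1c(O)c(C(=O)[C@H](C)CC)c(O)c(CC=C(C)C)c1O | intermediate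
7 | 2-bromoprop-2-en-1-ol | OCC(Br)=C | starting material
8 | [(2-bromoprop-2-en-1-yl)oxy](tert-butyl)dimethylsilane | C=C(Br)CO[Si](C)(C)C(C)(C)C | intermediate
9 | acetone | CC(C)=O | starting material
10 | [3-{[tert-butyl(dimethyl)silyl]oxy}prop-1-en-2-yl]lithium | [Li]C(=C)CO[Si](C)(C)C(C)(C)C | intermediate (not isolated)
11 | lithium 3-{[tert-butyl(dimethyl)silyl]oxymethyl}-2-methylbut-3-en-2-olate | [Li]OC(C)(C)C(=C)CO[Si](C)(C)C(C)(C)C | intermediate (not isolated)
12 | 3-{[tert-butyl(dimethyl)silyl]oxymethyl}-2-methylbut-3-en-2-yl acetate | CC(=O)OC(C)(C)C(=C)CO[Si](C)(C)C(C)(C)C | intermediate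
13 | 3-(hydroxymethyl)-2-methylbut-3-en-2-yl acetate | CC(=O)OC(C)(C)C(=C)CO | intermediate
14 | 3-formyl-2-methylbut-3-en-2-yl acetate | C=C(C=O)C(C)(C)OC(C)=O | intermediate
15 | 3-formyl-4-[3,5-dihydroxy-2,4-bis((2R)-2-methylbutanoyl)-1-(3-methylbut-2-en-1-yl)-6-oxocyclohexa-2,4-dien-1-yl]-2-methylbutan-2-yl acetate (formyl-bearing carbon unassigned) | O=C1C(C(=O)[C@H](C)CC)=C(O)C(C(=O)[C@H](C)CC)=C(O)C1(CC=C(C)C)CC(C=O)C(C)(C)OC(C)=O | intermediate (not isolated)
16 | 2-{[3,5-dihydroxy-2,4-bis((2R)-2-methylbutanoyl)-1-(3-methylbut-2-en-1-yl)-6-oxocyclohexa-2,4-dien-1-yl]methyl}-3-methylbut-2-enal | O=C1C(C(=O)[C@H](C)CC)=C(O)C(C(=O)[C@H](C)CC)=C(O)C1(CC=C(C)C)CC(C=O)=C(C)C | intermediate (not isolated)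
17 | (1R,5S,7R)-4-hydroxy-8,8-dimethyl-1,3-bis[(2R)-2-methylbutanoyl]-5-(3-methylbut-2-en-1-yl)-2,9-dioxobicyclo[3.3.1]non-3-ene-7-carbaldehyde | CC[C@@H](C)C(=O)[C@]12C(=O)C(C(=O)[C@H](C)CC)=C(O)[C@](CC=C(C)C)(C[C@@H](C=O)C1(C)C)C2=O | intermediate
18 | (1R,5S,7S)-4-hydroxy-7-(2-methoxyethenyl)-8,8-dimethyl-1,3-bis[(2R)-2-methylbutanoyl]-5-(3-methylbut-2-en-1-yl)bicyclo[3.3.1]non-3-ene-2,9-dione (E/Z mixture) | CC[C@@H](C)C(=O)[C@]12C(=O)C(C(=O)[C@H](C)CC)=C(O)[C@](CC=C(C)C)(C[C@@H](C=COC)C1(C)C)C2=O | intermediate (not isolated)
19 | 2-[(1R,5S,7S)-4-hydroxy-8,8-dimethyl-1,3-bis[(2R)-2-methylbutanoyl]-5-(3-methylbut-2-en-1-yl)-2,9-dioxobicyclo[3.3.1]non-3-en-7-yl]acetaldehyde | CC[C@@H](C)C(=O)[C@]12C(=O)C(C(=O)[C@H](C)CC)=C(O)[C@](CC=C(C)C)(C[C@@H](CC=O)C1(C)C)C2=O | intermediate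
20 | (1R,5S,7R)-4-hydroxy-8,8-dimethyl-1,3-bis[(2R)-2-methylbutanoyl]-5,7-bis(3-methylbut-2-en-1-yl)bicyclo[3.3.1]non-3-ene-2,9-dione | CC[C@@H](C)C(=O)[C@]12C(=O)C(C(=O)[C@H](C)CC)=C(O)[C@](CC=C(C)C)(C[C@@H](CC=C(C)C)C1(C)C)C2=O | intermediate
21 | (1R,5R,7R)-3-chloro-8,8-dimethyl-1,3-bis[(2R)-2-methylbutanoyl]-5,7-bis(3-methylbut-2-en-1-yl)bicyclo[3.3.1]nonane-2,4,9-trione (C3 epimers) | CC[C@@H](C)C(=O)[C@]12C(=O)C(Cl)(C(=O)[C@H](C)CC)C(=O)[C@](CC=C(C)C)(C[C@@H](CC=C(C)C)C1(C)C)C2=O | intermediate (not isolated)
22 | (1R,5S,7R)-3-chloro-4-hydroxy-8,8-dimethyl-1-[(2R)-2-methylbutanoyl]-5,7-bis(3-methylbut-2-en-1-yl)bicyclo[3.3.1]non-3-ene-2,9-dione | CC[C@@H](C)C(=O)[C@]12C(=O)C(Cl)=C(O)[C@](CC=C(C)C)(C[C@@H](CC=C(C)C)C1(C)C)C2=O | intermediate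
23 | (1S,5S,7R)-4-hydroxy-8,8-dimethyl-1-[(2R)-2-methylbutanoyl]-5,7-bis(3-methylbut-2-en-1-yl)bicyclo[3.3.1]non-3-ene-2,9-dione | CC[C@@H](C)C(=O)[C@]12C(=O)C=C(O)[C@](CC=C(C)C)(C[C@@H](CC=C(C)C)C1(C)C)C2=O | intermediate
24 | but-3-en-2-one (methyl vinyl ketone) | CC(=O)C=C | starting material
25 | (1S,5S,7R)-4-hydroxy-8,8-dimethyl-1-[(2R)-2-methylbutanoyl]-5,7-bis(3-methylbut-2-en-1-yl)-3-(3-oxobutyl)bicyclo[3.3.1]non-3-ene-2,9-dione | CC[C@@H](C)C(=O)[C@]12C(=O)C(CCC(C)=O)=C(O)[C@](CC=C(C)C)(C[C@@H](CC=C(C)C)C1(C)C)C2=O | intermediate
26 | (1S,5S,7R)-4-hydroxy-3-(3-hydroxy-3-methylbutyl)-8,8-dimethyl-1-[(2R)-2-methylbutanoyl]-5,7-bis(3-methylbut-2-en-1-yl)bicyclo[3.3.1]non-3-ene-2,9-dione | CC[C@@H](C)C(=O)[C@]12C(=O)C(CCC(C)(C)O)=C(O)[C@](CC=C(C)C)(C[C@@H](CC=C(C)C)C1(C)C)C2=O | target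

## Step count and risks

Total: 14 steps. Longest linear sequence: 11 steps (steps 4 to 14, from 7); the arene branch is 10 steps (steps 1 to 3, then 8 to 14).

**Step 8 (key step).** The second Michael addition has to join two fully substituted carbons and is reversible, so the reaction may stall at the open enal 16 or close through oxygen. The ion pair may also discriminate only weakly between the two acyl-bearing carbons, which would lower the proportion of the wanted core diastereomer. Fallback, changing the closure from an anionic Michael addition to a cationic cyclisation: 6 is prenylated a second time at the same carbon (5, NaOMe, MeOH) to give 3,5-dihydroxy-2,4-bis[(2R)-2-methylbutanoyl]-6,6-bis(3-methylbut-2-en-1-yl)cyclohexa-2,4-dien-1-one F1. N-(Phenylseleno)phthalimide with SnCl4 in CH2Cl2 at low temperature then forms a seleniranium ion on one prenyl group, and the acyl-bearing enol carbon attacks its tertiary end; this irreversible 6-endo closure makes the same C1–C8 bond and gives the C7 phenylselanyl bicycle F2. Radical allylation (allyltributylstannane, AIBN, benzene, 80 °C) replaces selenium by allyl from the open equatorial side to give the C7 allyl triketone F3, and cross-metathesis with 2-methylbut-2-ene (second-generation Grubbs catalyst) rejoins the route at 20. This path has no catalyst control; the two core diastereomers, distinguishable through the (R) side chains, would have to be separated.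

**Step 11.** Methoxide may attack a ring carbonyl of 21 and open ring A in place of removing the exocyclic acyl group, or the chlorinating agent may be consumed by a prenyl alkene. Fallback, changing the activation from halogenation to aminal formation: 20 is heated with benzene-1,2-diamine (EtOH, cat. AcOH, 60 °C). Condensation at the exocyclic carbonyl, the usual site for amines on 2-acyl-1,3-diones, gives the enaminone (1R,5S,7R)-3-{1-[(2-aminophenyl)amino]-2-methylbutylidene}-8,8-dimethyl-1-[(2R)-2-methylbutanoyl]-5,7-bis(3-methylbut-2-en-1-yl)bicyclo[3.3.1]nonane-2,4,9-trione F4. Its second amino group closes onto the same carbon, and aromatisation to a benzimidazole expels the 1,3-dione, so the route is rejoined directly at 23 and step 12 is not needed.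

**Step 9.** The basic ylide may enolise the C7 aldehyde, and the enolate can then open ring B by retro-Michael loss of the stabilised C1 enolate; the acidic hydrolysis may also start cyclisation of the C5 prenyl group onto the enol. Fallback, replacing the olefination by non-basic carbonyl addition: 17 is treated with CH2=CHMgBr and CeCl3 to give the allylic alcohol (1R,5S,7R)-4-hydroxy-7-(1-hydroxyprop-2-en-1-yl)-8,8-dimethyl-1,3-bis[(2R)-2-methylbutanoyl]-5-(3-methylbut-2-en-1-yl)bicyclo[3.3.1]non-3-ene-2,9-dione F5. Acetylation (Ac2O, pyridine, with mild methanolysis of any enol acetate) gives the allylic acetate F6. Pd(PPh3)4 with HCO2NH4 delivers hydride to the substituted end of the allyl complex and gives the C7 allyl triketone F3, and cross-metathesis with 2-methylbut-2-ene (second-generation Grubbs catalyst) rejoins the route at 20.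

**Step 14.** The organocerium reagent may also add to the C1 acyl or C9 ketone, or the side chain may be lost by retro-Michael reaction from the ring A enolate. Fallback, avoiding organometallic reagents: 3-hydroxy-3-methylbutanal F7 is prepared by selective oxidation of commercial 3-methylbutane-1,3-diol (TEMPO, PhI(OAc)2). It is combined with 23, L-proline and Hantzsch ester in CH2Cl2 at rt; Knoevenagel condensation at C3 followed by transfer hydrogenation of the alkylidene dione (three-component reductive alkylation of cyclic 1,3-diones) gives 26 directly and replaces steps 13 and 14.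

## Further compounds

F1 | step 8 | 3,5-dihydroxy-2,4-bis[(2R)-2-methylbutanoyl]-6,6-bis(3-methylbut-2-en-1-yl)cyclohexa-2,4-dien-1-one | O=C1C(C(=O)[C@H](C)CC)=C(O)C(C(=O)[C@H](C)CC)=C(O)C1(CC=C(C)C)CC=C(C)C
F2 | step 8 | (1R,5S)-4-hydroxy-8,8-dimethyl-1,3-bis[(2R)-2-methylbutanoyl]-5-(3-methylbut-2-en-1-yl)-7-(phenylselanyl)bicyclo[3.3.1]non-3-ene-2,9-dione (C7 unassigned) | CC[C@@H](C)C(=O)[C@]12C(=O)C(C(=O)[C@H](C)CC)=C(O)[C@](CC=C(C)C)(CC([Se]c3ccccc3)C1(C)C)C2=O
F3 | step 8 | (1R,5S,7R)-4-hydroxy-8,8-dimethyl-1,3-bis[(2R)-2-methylbutanoyl]-5-(3-methylbut-2-en-1-yl)-7-(prop-2-en-1-yl)bicyclo[3.3.1]non-3-ene-2,9-dione | CC[C@@H](C)C(=O)[C@]12C(=O)C(C(=O)[C@H](C)CC)=C(O)[C@](CC=C(C)C)(C[C@@H](CC=C)C1(C)C)C2=O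
F4 | step 11 | (1R,5S,7R)-3-{1-[(2-aminophenyl)amino]-2-methylbutylidene}-8,8-dimethyl-1-[(2R)-2-methylbutanoyl]-5,7-bis(3-methylbut-2-en-1-yl)bicyclo[3.3.1]nonane-2,4,9-trione (side-chain centre as in 20) | CC[C@@H](C)C(=O)[C@]12C(=O)C(=C(Nc3ccccc3N)[C@H](C)CC)C(=O)[C@](CC=C(C)C)(C[C@@H](CC=C(C)C)C1(C)C)C2=O
F5 | step 9 | (1R,5S,7R)-4-hydroxy-7-(1-hydroxyprop-2-en-1-yl)-8,8-dimethyl-1,3-bis[(2R)-2-methylbutanoyl]-5-(3-methylbut-2-en-1-yl)bicyclo[3.3.1]non-3-ene-2,9-dione (carbinol epimers) | CC[C@@H](C)C(=O)[C@]12C(=O)C(C(=O)[C@H](C)CC)=C(O)[C@](CC=C(C)C)(C[C@@H](C(O)C=C)C1(C)C)C2=O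
F6 | step 9 | 1-[(1R,5S,7R)-4-hydroxy-8,8-dimethyl-1,3-bis[(2R)-2-methylbutanoyl]-5-(3-methylbut-2-en-1-yl)-2,9-dioxobicyclo[3.3.1]non-3-en-7-yl]prop-2-en-1-yl acetate (carbinol epimers) | CC[C@@H](C)C(=O)[C@]12C(=O)C(C(=O)[C@H](C)CC)=C(O)[C@](CC=C(C)C)(C[C@@H](C(OC(C)=O)C=C)C1(C)C)C2=O
F7 | step 14 | 3-hydroxy-3-methylbutanal | CC(C)(O)CC=O
A1 | alternative 1 | 1,3-dioxoisoindolin-2-yl 2-{[3-chloro-2-methoxy-1-(3-methylbut-2-en-1-yl)-4,6-dioxo-5-(propan-2-ylidene)cyclohex-2-en-1-yl]methyl}-5-methylhex-4-enoate (ring carbon configured as C5 of 26; ester-bearing carbon unassigned) | CC(C)=C1C(=O)C(Cl)=C(OC)[C@](CC=C(C)C)(CC(CC=C(C)C)C(=O)ON2C(=O)c3ccccc3C2=O)C1=O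
A2 | alternative 1 | 3-chloro-4-methoxy-8,8-dimethyl-5,7-bis(3-methylbut-2-en-1-yl)bicyclo[3.3.1]non-3-ene-2,9-dione with hydrogen at C1 (core configured as in 26) | [C@H]12C(=O)C(Cl)=C(OC)[C@](CC=C(C)C)(C[C@@H](CC=C(C)C)C1(C)C)C2=O
A3 | alternative 2 | tert-butyl(dimethyl)[(6-methyl-3-methylidenehepta-1,5-dien-2-yl)oxy]silane | C=C(O[Si](C)(C)C(C)(C)C)C(=C)CC=C(C)C
A4 | alternative 2 | 3-(3-methylbut-2-enoyl)-1,3-oxazolidin-2-one | CC(C)=CC(=O)N1CCOC1=O
A5 | alternative 2 | 3-{[(1R)-4-{[tert-butyl(dimethyl)silyl]oxy}-6,6-dimethyl-3-(3-methylbut-2-en-1-yl)cyclohex-3-en-1-yl]carbonyl}-1,3-oxazolidin-2-one | CC(C)=CCC1=C(O[Si](C)(C)C(C)(C)C)CC(C)(C)[C@H](C(=O)N2CCOC2=O)C1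
A6 | alternative 3 | cis-fused 7a-hydroxy-4-methoxy-1,1-dimethyl-2,3a-bis(3-methylbut-2-en-1-yl)-1,2,3,3a,7,7a-hexahydro-6H-inden-6-one | O=C1C=C(OC)[C@]2(CC=C(C)C)C[C@@H](CC=C(C)C)C(C)(C)[C@]2(O)C1
A7 | alternative 3 | 4-methoxy-8,8-dimethyl-5,7-bis(3-methylbut-2-en-1-yl)bicyclo[3.3.1]non-3-ene-2,9-dione with hydrogen at C1 and C3 (core configured as in 26) | [C@H]12C(=O)C=C(OC)[C@](CC=C(C)C)(C[C@@H](CC=C(C)C)C1(C)C)C2=O
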